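What strikes me first in this flask is its slowness: even with the whole charge of initiator turned into living ends, growth gives free monomer a decay time of 207 s, longer than the 90 s on offer.

free monomer 36 mM; initiator 0.36 mM; time 1.5 min

    monomer in chains + living end → free monomer + living end, rate k1*[living end] as long as [monomer in chains] is above zero (k1 = 0.0685 s⁻¹)
    free monomer + initiator → living end + monomer in chains (k2 = 5.28 L mol⁻¹ s⁻¹)
    free monomer + living end → monomer in chains + living end, rate k3*[living end]*[free monomer] (k3 = 13.4 L mol⁻¹ s⁻¹)

* average number of monomer units in a chain (chains begun, living or dead) at 1.5 min
* part of the free monomer that has reacted at 1.5 min

- the average divides the monomer in chains by the number of chains begun, living and dead together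
- run time (flask): 1.5 min

My first estimate lets free monomer decay with that time and nothing else, which gives 35.3% reacted. The objection is that living ends also give monomer back, at a rate that does not depend on c(free monomer), so the scale needs another zero. I take the case where adding and losing are equal: the balance concentration, the c(free monomer) at which growth and unzipping cancel, 0.0685 s⁻¹ over 13.4 L mol⁻¹ s⁻¹, or 5.11 mM, the equilibrium monomer concentration. What decays is the excess over this balance, so the part reacted falls to 30.2%.

But the living ends are not there from the first moment. A start takes on average 5.26 s, shorter than the run, so I keep the estimate and shorten the clock by that lag. Each start also swallows one free monomer, which takes 0.36 mM off the excess. Then c(free monomer) comes to 25.4 mM, so 29.5% has reacted, and 0.36 mM of chains begun hold 29.5 units each. I commit to that.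

The forecast says 29.4 units and 29.4% reacted, holding that “Initiation is finished within the first several seconds”.

The simulation gives 29.4 units per chain and 29.4% reacted. Left for 15.0 min, this flask reads 84.7% reacted, less than the 85.8% that the balance concentration allows. In the neighbouring flask charged with 14 mM of free monomer, the balance stays 5.11 mM, the lag becomes 13.5 s, and the same reckoning leaves 11.0 mM, which means 21.4% reacted and 8.33 units per chain. That neighbouring flask gives 21.4% reacted and 8.33 units.

The numbers belong to no real substance; the run is a simulation.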